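## Structural features

The target has two rings, a benzene ring and a 2,2-disubstituted oxirane, joined through the quaternary oxirane carbon, which is the only stereocenter (S). That carbon carries the aryl group, the ring oxygen, the ring CH2 and an acetoxymethyl group. The two CH2–O arms differ only in what their oxygen atoms carry, so the stereocenter exists only while the arms stay differentiated. The arene is 1,2,4-trisubstituted: C1 bears the oxirane, C2 a phenolic isobutyrate, and C4 an isobutyryloxymethyl group that is meta to the phenol oxygen and so cannot leave through a quinone methide. The fragile points are: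

- the tertiary benzylic oxirane, which is sensitive to acid and to a free ortho phenoxide;
- the aryl ester, which is sensitive to nucleophiles and can transfer its acyl group to a hydroxyl on the ortho side chain;
- any stage with a free alkoxide beside the oxirane (Payne rearrangement) or an acetate on one arm with a free hydroxyl on the other (acyl shift), since each of these leads to the enantiomer.

No stereocenters are adjacent, so the difficulty is the absolute configuration of a fully substituted benzylic carbon flanked by two nearly identical arms. The key step uses the fact that the phenol oxygen on aryl C2 lies four atoms from the carbon of one arm (O–C2–C1–Cq–C). With that arm raised to the carboxyl level, the two close into the five-membered lactone of a benzofuran-2(3H)-one whose C3 is the future quaternary carbon. This ring is absent from the target; it makes C3–H acidic, fixes the enolate geometry and distinguishes the arms by oxidation level.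

## Logic of the disconnections

**22 to 21.** The acetate O–acyl bond is cut first. An acetyl group on this arm would migrate if a free hydroxyl or an alkoxide appeared on the other arm or on the tertiary oxygen, so it is installed last. This leaves a molecule with only the two isobutyrates. The forward step must acylate 21 without forming its alkoxide.

**21 to 20.** The O–H of the free arm is traced to an O–benzyl bond of a 4-methoxybenzyl ether. An ether cannot migrate, is a poor leaving group next to an enolate, and can be removed oxidatively at neutral pH. The forward step must have water capture the oxocarbenium ion before the oxirane oxygen does.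

**20 to 18 (through 19).** The oxirane CH2–O bond is cut, not the Cq–O bond. The C–O bond at the stereocenter is therefore carried through unchanged from the step that made it. This gives a 1,2-diol with a primary and a tertiary hydroxyl. The forward step needs sulfonylation of the primary hydroxyl only, and a 3-exo-tet closure that is faster than acyl transfer from the neighbouring aryl ester.

**18 to 17 and 7.** The aryl O–acyl bond is cut. The phenol must be acylated before the oxirane exists, because a free phenoxide ortho to it would open it. This leads back to a triol. The forward step must acylate the phenol in the presence of two aliphatic hydroxyls.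

**17 to 15.** The phenol oxygen and the carbon of the CH2OH arm, raised to the acyl level, are reconnected as the aryl O–C(=O) bond of a lactone. This ring is made only for control and is absent from the target. In 15 the phenol is masked and the two arms sit at different oxidation levels. The forward step needs a hydride that reduces the activated aryl lactone and spares the benzylic isobutyrate.

**15 to 14.** The C3–O bond is cut, leaving a C–H acid. The stereocenter disappears, so racemic 14 suffices and all of it passes through one planar enolate. The forward step needs a chiral base and oxidant pair that selects one enolate face and oxidises faster than the enolate expels its β-alkoxide.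

**14 to 13 to 12.** The lactone O–C(=O) bond is cut to a phenol and an ethyl ester, then the phenol O–Si bond. The enolate alkylation and the cross-coupling need an open-chain ester and a masked phenol. The benzylic oxygen already carries its isobutyrate at this stage, because an aryl lactone is an active ester that a free primary alcohol would open intermolecularly. The forward closure must work under acid mild enough for the benzylic ether, with removal of ethanol.

**12 to 11 and 3.** The bond from the α-carbon to the CH2O carbon is cut. The arm arrives already protected and differentiated from the ester carbon. The forward step needs C-alkylation of a lithium enolate by a labile α-chloro ether in the presence of an isobutyrate.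

**11 to 8 and 9 (through 10).** The aryl–CH2 bond is cut, giving an aryl bromide and a two-carbon zinc enolate. The forward coupling must be neutral enough for the ester and the silyl ether and must work at an electron-rich, ortho-substituted bromide.

**8 to 6 and 7, 6 to 5, 5 to 4.** The benzylic O–acyl bond, the benzylic C–O oxidation level and the phenol O–Si bond are adjusted in turn. The phenol is silylated while the benzylic carbon is still an ester, so two hydroxyls never have to be told apart. The forward reduction must leave the aryl bromide intact.

**3 to 2 to 1.** The C–Cl bond and then the O–CH2(S) bond are cut. The chloromethyl ether is too labile to store, so the forward route makes it from the stable O,S-acetal and uses it at once.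

## Other disconnections considered

Alternative 1: The oxirane CH2 is removed altogether (the Cq–CH2 and CH2–O bonds), leading to ketone A1. In the forward step dimethyloxosulfonium methylide would add to A1 under the LaLi3(binaphthoxide)3 complex with a triarylphosphine oxide and close to oxirane A2.

- In its favour: ring and stereocenter would form in one step from an achiral ketone, with no lactone detour. A1 should be reachable in a few steps from the same aryl bromide by metalation and acylation with an alkoxyacetic acid derivative. On step count up to the oxirane this alternative is the better one.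
- Against it: this catalyst distinguishes the two carbonyl flanks mainly by size and is at its best when one is a methyl group. In A1 the flanks are a hindered ortho-silyloxy aryl group and a coordinating, enolisable alkoxymethyl group. The ylide would also attack aryl and alkyl esters, so A2 must carry silyl ethers. Exchanging the phenolic silyl ether for the isobutyrate after the oxirane exists would pass through a phenoxide ortho to the oxirane, which can open it by 5-exo attack.
- Comparison: both plans rely on a catalyst choosing a face, and the ether removal and acetylation at the end are the same (equal). The chosen plan is structurally safer because its aryl ester is in place before the oxirane is made, and its enolate geometry is fixed by a ring, whereas A1 can bind the catalyst in more than one way.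

Alternative 2: The aryl–Cq bond is cut. Boronate A3 would add to the ketone carbonyl of keto ester A4 under [RhCl(C2H4)2]2 (monovalent rhodium) and a chiral diene, giving hydroxy ester A5.

- In its favour: the route is convergent, joins two achiral pieces of similar size and uses an activated acceptor. The tertiary alcohol next to a carboxyl carbon is the same pattern as in 15, so the later ester reduction equals the lactone reduction of the chosen plan. There is no lactonisation equilibrium to manage, and the number of steps to the stereocenter should be equal or somewhat lower.
- Against it: ortho-silyloxy arylboron reagents transmetalate slowly and protodeboronate under the basic aqueous conditions. A4 is enolisable and carries a β-alkoxy group. In A5 as drawn (S), the ester and ether arms are interchanged in space relative to the carbonyl and ether arms of 15. The ester carbon of A5 would therefore have to become the acetoxymethyl carbon and the ether arm the oxirane CH2. That sends the sequence through an acetate on one arm with the other arm free, the migration-prone situation the chosen plan avoids. The mirror-image ligand would remove this problem and allow the end game of the chosen plan.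
- Comparison: the silyl ethers of A5 must still be exchanged for isobutyrates before the oxirane is closed, so the overall length would be about equal. Mechanistically both plans ask a catalyst to tell apart two oxygenated flanks of similar size. The chosen plan has the more rigid substrate; the alternative has the more convergent assembly.

Alternative 3: The oxirane CH2–O bond is traced to bromohydrin A7, and A7 to the symmetric oxetanol A6. In the forward step Me3SiBr and a chiral squaramide hydrogen-bond donor would open A6 at one of its two enantiotopic ring CH2 groups, breaking a ring C–O bond and forming a C–Br bond.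

- In its favour: the two arms would be differentiated in the very step that creates chirality, from a symmetric precursor, and neither arm needs a protecting group. Base closure of A7 would give 21, after which the last step is the same as in the chosen plan. On step economy this alternative is clearly the better one.
- Against it: the silyl bromide would also silylate the free tertiary hydroxyl of A6. The catalyst must bind an oxetane oxygen flanked by a fully substituted carbon that carries an ortho-acyloxy arene. A7 is a free diol whose base closure generates the alkoxide of 21, which a Payne rearrangement would convert into the enantiomer. Making A6 by aryl-metal addition also excludes the esters and requires a protecting-group exchange next to a tertiary benzylic alcohol.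
- Comparison: the acyl-transfer risk of a tertiary hydroxyl ortho to an aryl ester is shared with 18 (equal). The chosen plan closes the oxirane while the second arm is still an ether, so no alkoxide sits next to the finished oxirane. The alternative gives up this safeguard in exchange for brevity.

Key step: step 10

Assumption: which pseudoenantiomeric cinchona catalyst gives the 3R alcohol cannot be assigned in advance for this substrate; the quinidine-derived squaramide is written, and its quinine-derived counterpart would be used if the opposite face were preferred.

Abbreviations: TBS = tert-butyl(dimethyl)silyl; PMB = 4-methoxybenzyl.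

## Steps

Step 1
Reactants: 1 4-methoxybenzyl alcohol
Product: 2 4-methoxybenzyl methylthiomethyl ether (1-methoxy-4-{[(methylsulfanyl)methoxy]methyl}benzene)
Conditions: NaH, ClCH2SMe, NaI (cat.), DME, 0 °C to rt
Reagents that add atoms: chloromethyl methyl sulfide, CSCCl
Why: Williamson ether synthesis; the sodium alkoxide displaces chloride from the α-chloro sulfide, which is activated by the adjacent sulfur and by in situ exchange to the iodide.

Step 2
Reactants: 2 4-methoxybenzyl methylthiomethyl ether
Product: 3 4-methoxybenzyl chloromethyl ether (1-[(chloromethoxy)methyl]-4-methoxybenzene)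
Conditions: SO2Cl2 (1.0 equiv), CH2Cl2, −78 °C; volatiles removed cold; used at once
Reagents that add atoms: sulfuryl chloride, O=S(=O)(Cl)Cl
Why: Chlorinolysis of the O,S-acetal: sulfur is chlorinated, methanesulfenyl chloride leaves and chloride captures the oxocarbenium ion; this is the usual entry to alkoxymethyl chlorides from methylthiomethyl ethers, and the labile product is not purified.

Step 3
Reactants: 4 methyl 4-bromo-3-hydroxybenzoate
Product: 5 methyl 4-bromo-3-[tert-butyl(dimethyl)silyloxy]benzoate
Conditions: TBSCl, imidazole, DMF, rt
Reagents that add atoms: tert-butyl(chloro)dimethylsilane, CC(C)(C)[Si](C)(C)Cl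
Why: Imidazole-promoted silylation of the phenol while the benzylic carbon is still an ester, so no choice between two hydroxyl groups is needed.

Step 4
Reactants: 5 methyl 4-bromo-3-[tert-butyl(dimethyl)silyloxy]benzoate
Product: 6 {4-bromo-3-[tert-butyl(dimethyl)silyloxy]phenyl}methanol
Conditions: i-Bu2AlH (2.5 equiv), CH2Cl2, −78 to 0 °C; aq. potassium sodium tartrate
Reagents that add atoms: none
Why: Hydride reduction of the aryl ester to the benzylic alcohol; at low temperature the aluminium hydride leaves the aryl bromide and the aryl silyl ether untouched.

Step 5
Reactants: 6 {4-bromo-3-[tert-butyl(dimethyl)silyloxy]phenyl}methanol, 7 isobutyric anhydride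
Product: 8 4-bromo-3-[tert-butyl(dimethyl)silyloxy]benzyl 2-methylpropanoate
Conditions: Et3N, DMAP (cat.), CH2Cl2, 0 °C to rt
Reagents that add atoms: none
Why: Nucleophile-catalysed acylation of the primary alcohol; the isobutyrate the target needs here is installed before any lactone exists, because an aryl lactone is an active ester that a free primary alcohol would open.

Step 6
Reactants: 8 4-bromo-3-[tert-butyl(dimethyl)silyloxy]benzyl 2-methylpropanoate, 9 ethyl bromoacetate
Product: 11 ethyl 2-{2-[tert-butyl(dimethyl)silyloxy]-4-[(2-methylpropanoyloxy)methyl]phenyl}acetate, via bromo(2-ethoxy-2-oxoethyl)zinc 10 (not isolated)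
Conditions: 9, Zn dust (Me3SiCl-activated), THF, rt; then 8, Pd2(dba)3 (1 mol%), XPhos (4 mol%), THF, 60 °C
Reagents that add atoms: none
Why: Negishi-type α-arylation with a Reformatsky reagent: oxidative addition of the aryl bromide to zerovalent palladium, transmetalation of the zinc enolate and reductive elimination. The neutral zinc enolate tolerates the isobutyrate and the silyl ether, and a bulky biaryl phosphine is used instead of triphenylphosphine because the bromide is electron-rich and ortho-substituted.

Step 7
Reactants: 11 ethyl 2-{2-[tert-butyl(dimethyl)silyloxy]-4-[(2-methylpropanoyloxy)methyl]phenyl}acetate, 3 4-methoxybenzyl chloromethyl ether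
Product: 12 ethyl 2-{2-[tert-butyl(dimethyl)silyloxy]-4-[(2-methylpropanoyloxy)methyl]phenyl}-3-[(4-methoxybenzyl)oxy]propanoate (racemic)
Conditions: LiN(SiMe3)2 (1.05 equiv), THF, −78 °C; then 3 (1.3 equiv), −78 to −40 °C
Reagents that add atoms: none
Why: Lithium enolate alkylation; the arylacetate proton is far more acidic than the tertiary α-hydrogen of the isobutyrate, so one equivalent of amide base forms only the desired enolate, which the reactive α-chloro ether alkylates at carbon. The new stereocenter forms as a racemate and is erased again in step 10.

Step 8
Reactants: 12 ethyl 2-{2-[tert-butyl(dimethyl)silyloxy]-4-[(2-methylpropanoyloxy)methyl]phenyl}-3-[(4-methoxybenzyl)oxy]propanoate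
Product: 13 ethyl 2-{2-hydroxy-4-[(2-methylpropanoyloxy)methyl]phenyl}-3-[(4-methoxybenzyl)oxy]propanoate (racemic)
Conditions: Bu4NF (1.2 equiv), AcOH (1.5 equiv), THF, 0 °C
Reagents that add atoms: none
Why: Fluoride cleavage of the aryl silyl ether; acetic acid buffers the phenoxide so that neither ester enolisation nor β-elimination of the alkoxide is triggered, and the alkyl esters are unaffected.

Step 9
Reactants: 13 ethyl 2-{2-hydroxy-4-[(2-methylpropanoyloxy)methyl]phenyl}-3-[(4-methoxybenzyl)oxy]propanoate
Product: 14 {3-[(4-methoxybenzyloxy)methyl]-2-oxo-2,3-dihydro-1-benzofuran-6-yl}methyl 2-methylpropanoate (racemic)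
Conditions: PPTS (0.2 equiv), toluene, 100 °C, 5 Å molecular sieves as ethanol trap
Reagents that add atoms: none
Why: Acid-catalysed intramolecular transesterification (5-exo-trig lactonisation of the phenol onto the ethyl ester); the equilibrium with the hydroxy ester is driven by removing ethanol, and the weak pyridinium acid is chosen to spare the 4-methoxybenzyl ether and the benzylic ester.

Step 10
Reactants: 14 {3-[(4-methoxybenzyloxy)methyl]-2-oxo-2,3-dihydro-1-benzofuran-6-yl}methyl 2-methylpropanoate
Product: 15 {(3R)-3-hydroxy-3-[(4-methoxybenzyloxy)methyl]-2-oxo-2,3-dihydro-1-benzofuran-6-yl}methyl 2-methylpropanoate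
Conditions: squaramide of 9-amino-9-deoxy-epi-quinidine and 3,5-bis(trifluoromethyl)aniline (10 mol%), (±)-trans-2-(benzenesulfonyl)-3-phenyloxaziridine (1.5 equiv), toluene, −20 °C
Reagents that add atoms: 2-(benzenesulfonyl)-3-phenyloxaziridine, O=S(=O)(c1ccccc1)N1OC1c1ccccc1
Why: The quinuclidine nitrogen of the catalyst removes the C3 proton of 14, which is acidic because the anion is an aromatic benzofuran-2-olate, and the ammonium–enolate ion pair is held in the chiral pocket by the squaramide N–H bonds. C3 of the enolate attacks the oxaziridine oxygen in a substitution at oxygen, the N–O bond breaks, the fragment collapses to the sulfonyl imine, and the alkoxide is protonated by the ammonium ion, which returns the catalyst. The closest known reaction type is the chiral-base-catalysed asymmetric α-hydroxylation of 3-substituted oxindoles and cyclic β-keto esters with N-sulfonyl oxaziridines; 3-alkylbenzofuranones are the same kind of pronucleophile but less studied. No ring is closed; one C–O bond and one stereocenter are formed. The configuration at C3 is set by the catalyst, which shields one face of the planar enolate whose geometry is locked by the lactone ring, and because C3 is planarised both enantiomers of racemic 14 converge on 15. The step needs oxidation to outrun β-elimination of 4-methoxybenzyl oxide from the enolate; the poor leaving group, the aromatic stabilisation of the enolate and the weak base at low temperature work in this direction. The benzylic isobutyrate has no proton that a tertiary amine can remove, and the product has no α-hydrogen, so it cannot racemise by enolisation.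

Step 11
Reactants: 15 {(3R)-3-hydroxy-3-[(4-methoxybenzyloxy)methyl]-2-oxo-2,3-dihydro-1-benzofuran-6-yl}methyl 2-methylpropanoate
Product: 17 3-hydroxy-4-{(2S)-1,2-dihydroxy-3-[(4-methoxybenzyl)oxy]propan-2-yl}benzyl 2-methylpropanoate, via hydroxy aldehyde 16 (not isolated)
Conditions: NaBH4 (3 equiv), THF/EtOH 4:1, 0 °C; aq. NH4Cl
Reagents that add atoms: none
Why: Borohydride reduction of an activated ester: the aryl lactone flanked by the hydroxyl group is reduced through the ring-opened hydroxy aldehyde to the primary alcohol, while the unactivated, branched benzylic isobutyrate should survive at 0 °C. No bond at the stereocenter is broken, and the near-neutral work-up avoids ionising the benzylic tertiary alcohol ortho to the free phenol.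

Step 12
Reactants: 17 3-hydroxy-4-{(2S)-1,2-dihydroxy-3-[(4-methoxybenzyl)oxy]propan-2-yl}benzyl 2-methylpropanoate, 7 isobutyric anhydride
Product: 18 2-{(2S)-1,2-dihydroxy-3-[(4-methoxybenzyl)oxy]propan-2-yl}-5-[(2-methylpropanoyloxy)methyl]phenyl 2-methylpropanoate
Conditions: 7 (1.05 equiv), Et3N (1.1 equiv), CH2Cl2, −20 to 0 °C, no acyl-transfer catalyst
Reagents that add atoms: none
Why: Phenoxide-selective acylation: with an amine base and no acyl-transfer catalyst only the acidic phenol reacts with the anhydride at low temperature, the neopentyl-type primary hydroxyl and the tertiary hydroxyl being much slower.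

Step 13
Reactants: 18 2-{(2S)-1,2-dihydroxy-3-[(4-methoxybenzyl)oxy]propan-2-yl}-5-[(2-methylpropanoyloxy)methyl]phenyl 2-methylpropanoate
Product: 20 2-{(2S)-2-[(4-methoxybenzyloxy)methyl]oxiran-2-yl}-5-[(2-methylpropanoyloxy)methyl]phenyl 2-methylpropanoate, via primary tosylate 19 (not isolated)
Conditions: TsCl (1.2 equiv), Et3N, Me3N·HCl (10 mol%), CH2Cl2, 0 °C; then DBU (2 equiv), 0 °C to rt
Reagents that add atoms: none
Why: Selective sulfonylation of the primary hydroxyl (the tertiary one is inert), then base-induced intramolecular Williamson closure, 3-exo-tet, of the tertiary oxygen onto the CH2–OTs carbon. The C–O bond at the stereocenter is retained, so the configuration set in step 10 is carried into the oxirane.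

Step 14
Reactants: 20 2-{(2S)-2-[(4-methoxybenzyloxy)methyl]oxiran-2-yl}-5-[(2-methylpropanoyloxy)methyl]phenyl 2-methylpropanoate
Product: 21 2-[(2R)-2-(hydroxymethyl)oxiran-2-yl]-5-[(2-methylpropanoyloxy)methyl]phenyl 2-methylpropanoate
Conditions: DDQ (1.3 equiv), CH2Cl2/pH 7 phosphate buffer 10:1, 0 °C to rt
Reagents that add atoms: none
Why: Oxidative cleavage of the 4-methoxybenzyl ether by hydride abstraction and hydrolysis of the oxocarbenium ion; the buffered two-phase medium keeps the tertiary benzylic oxirane and the esters away from acid. The descriptor changes from S to R only because the priorities of the two arms change.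

Step 15
Reactants: 21 2-[(2R)-2-(hydroxymethyl)oxiran-2-yl]-5-[(2-methylpropanoyloxy)methyl]phenyl 2-methylpropanoate
Product: 22 2-[(2S)-2-(acetoxymethyl)oxiran-2-yl]-5-[(2-methylpropanoyloxy)methyl]phenyl 2-methylpropanoate (CNP0151517.1)
Conditions: Ac2O, pyridine, DMAP (cat.), CH2Cl2, 0 °C
Reagents that add atoms: acetic anhydride, CC(=O)OC(C)=O
Why: Nucleophile-catalysed O-acetylation under amine conditions; no alkoxide of the epoxy alcohol is formed, so a Payne rearrangement, which would lead to the enantiomer, is avoided.

## Compound list

1 | 4-methoxybenzyl alcohol | COc1ccc(CO)cc1 | starting material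
2 | 4-methoxybenzyl methylthiomethyl ether | COc1ccc(COCSC)cc1 | intermediate
3 | 4-methoxybenzyl chloromethyl ether | COc1ccc(COCCl)cc1 | intermediate
4 | methyl 4-bromo-3-hydroxybenzoate | COC(=O)c1ccc(Br)c(O)c1 | starting material
5 | methyl 4-bromo-3-[tert-butyl(dimethyl)silyloxy]benzoate | COC(=O)c1ccc(Br)c(O[Si](C)(C)C(C)(C)C)c1 | intermediate
6 | {4-bromo-3-[tert-butyl(dimethyl)silyloxy]phenyl}methanol | OCc1ccc(Br)c(O[Si](C)(C)C(C)(C)C)c1 | intermediate
7 | isobutyric anhydride | CC(C)C(=O)OC(=O)C(C)C | starting material
8 | 4-bromo-3-[tert-butyl(dimethyl)silyloxy]benzyl 2-methylpropanoate | CC(C)C(=O)OCc1ccc(Br)c(O[Si](C)(C)C(C)(C)C)c1 | intermediate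
9 | ethyl bromoacetate | CCOC(=O)CBr | starting material
10 | bromo(2-ethoxy-2-oxoethyl)zinc | CCOC(=O)C[Zn]Br | intermediate
11 | ethyl 2-{2-[tert-butyl(dimethyl)silyloxy]-4-[(2-methylpropanoyloxy)methyl]phenyl}acetate | CCOC(=O)Cc1ccc(COC(=O)C(C)C)cc1O[Si](C)(C)C(C)(C)C | intermediate
12 | ethyl 2-{2-[tert-butyl(dimethyl)silyloxy]-4-[(2-methylpropanoyloxy)methyl]phenyl}-3-[(4-methoxybenzyl)oxy]propanoate (racemic) | CCOC(=O)C(COCc1ccc(OC)cc1)c1ccc(COC(=O)C(C)C)cc1O[Si](C)(C)C(C)(C)C | intermediate
13 | ethyl 2-{2-hydroxy-4-[(2-methylpropanoyloxy)methyl]phenyl}-3-[(4-methoxybenzyl)oxy]propanoate (racemic) | CCOC(=O)C(COCc1ccc(OC)cc1)c1ccc(COC(=O)C(C)C)cc1O | intermediate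
14 | {3-[(4-methoxybenzyloxy)methyl]-2-oxo-2,3-dihydro-1-benzofuran-6-yl}methyl 2-methylpropanoate (racemic) | COc1ccc(COCC2C(=O)Oc3cc(COC(=O)C(C)C)ccc32)cc1 | intermediate
15 | {(3R)-3-hydroxy-3-[(4-methoxybenzyloxy)methyl]-2-oxo-2,3-dihydro-1-benzofuran-6-yl}methyl 2-methylpropanoate | COc1ccc(COC[C@@]2(O)C(=O)Oc3cc(COC(=O)C(C)C)ccc32)cc1 | intermediate
16 | 3-hydroxy-4-{(2R)-2-hydroxy-1-[(4-methoxybenzyl)oxy]-3-oxopropan-2-yl}benzyl 2-methylpropanoate | COc1ccc(COC[C@@](O)(C=O)c2ccc(COC(=O)C(C)C)cc2O)cc1 | intermediate
17 | 3-hydroxy-4-{(2S)-1,2-dihydroxy-3-[(4-methoxybenzyl)oxy]propan-2-yl}benzyl 2-methylpropanoate | COc1ccc(COC[C@@](O)(CO)c2ccc(COC(=O)C(C)C)cc2O)cc1 | intermediate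
18 | 2-{(2S)-1,2-dihydroxy-3-[(4-methoxybenzyl)oxy]propan-2-yl}-5-[(2-methylpropanoyloxy)methyl]phenyl 2-methylpropanoate | COc1ccc(COC[C@@](O)(CO)c2ccc(COC(=O)C(C)C)cc2OC(=O)C(C)C)cc1 | intermediate
19 | 2-{(2R)-2-hydroxy-1-[(4-methoxybenzyl)oxy]-3-[(4-methylbenzenesulfonyl)oxy]propan-2-yl}-5-[(2-methylpropanoyloxy)methyl]phenyl 2-methylpropanoate | COc1ccc(COC[C@@](O)(COS(=O)(=O)c3ccc(C)cc3)c2ccc(COC(=O)C(C)C)cc2OC(=O)C(C)C)cc1 | intermediate
20 | 2-{(2S)-2-[(4-methoxybenzyloxy)methyl]oxiran-2-yl}-5-[(2-methylpropanoyloxy)methyl]phenyl 2-methylpropanoate | COc1ccc(COC[C@]2(c3ccc(COC(=O)C(C)C)cc3OC(=O)C(C)C)CO2)cc1 | intermediate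
21 | 2-[(2R)-2-(hydroxymethyl)oxiran-2-yl]-5-[(2-methylpropanoyloxy)methyl]phenyl 2-methylpropanoate | OC[C@]1(c2ccc(COC(=O)C(C)C)cc2OC(=O)C(C)C)CO1 | intermediate
22 | 2-[(2S)-2-(acetoxymethyl)oxiran-2-yl]-5-[(2-methylpropanoyloxy)methyl]phenyl 2-methylpropanoate | CC(=O)OC[C@]1(c2ccc(COC(=O)C(C)C)cc2OC(=O)C(C)C)CO1 | target

## Step count and least certain steps

Total step count: 15, of which two (steps 1 and 2) form the short branch to 3. Longest linear sequence: 13 steps (steps 3 to 15, from 4 to 22).

**Step 10 (key step).** The most likely failure is β-elimination of the alkoxymethyl group from the enolate, giving a 3-methylene lactone. Further risks are insufficient face selection (the 3-substituent is small and flexible), slow oxidation of the catalyst's tertiary amine by the oxaziridine, and Mannich-type capture of the enolate by the sulfonyl imine as it accumulates. The fallback moves the source of chirality from the catalyst to the oxidant. 14 would be converted into its sodium enolate with NaN(SiMe3)2 in THF at −78 °C and oxidised with a stoichiometric enantiopure (camphorsulfonyl)oxaziridine, written here as the (1S) reagent and to be exchanged for its antipode if the sense is wrong. Its ketimine by-product does not add enolates. This returns to the route at 15 and makes no new compound (F0).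

**Step 7.** The chloromethyl ether 3 may decompose before it is consumed, and O-alkylation or proton transfer between product and enolate may lower the amount of mono-C-alkylated ester. The fallback builds the arm in two operations with stable reagents. The lithium enolate of 11 would be hydroxymethylated with monomeric formaldehyde at −78 °C to ethyl 2-{2-[tert-butyl(dimethyl)silyloxy]-4-[(2-methylpropanoyloxy)methyl]phenyl}-3-hydroxypropanoate F1. The hydroxyl would then be etherified with 4-methoxybenzyl 2,2,2-trichloroacetimidate and catalytic camphorsulfonic acid, returning to the route at 12.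

**Step 9.** Ring closure may stop short because the aryl lactone and ethanol re-equilibrate with the hydroxy ester, and a stronger acid or higher temperature would begin to remove the 4-methoxybenzyl ether. The fallback closes the ring irreversibly from the acid. 13 would be saponified with LiOH in aqueous THF at 0 °C, which also cleaves the isobutyrate, to 2-[2-hydroxy-4-(hydroxymethyl)phenyl]-3-[(4-methoxybenzyl)oxy]propanoic acid F2. F2 would be cyclised with EDC·HCl at high dilution to 6-(hydroxymethyl)-3-{[(4-methoxybenzyl)oxy]methyl}-1-benzofuran-2(3H)-one F3. F3 would be acylated without delay with 7 and pyridine at 0 °C, returning to the route at 14.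

**Step 13.** The tertiary alkoxide may attack the neighbouring aryl isobutyrate through a six-membered transition state instead of closing the oxirane; the phenoxide released would then displace the tosylate and give a dihydrobenzofuran. The fallback avoids both the sulfonate and the free alkoxide. 18 would be treated with triphenylphosphine and diisopropyl azodicarboxylate in toluene (Mitsunobu-type cyclodehydration). The less hindered primary oxygen becomes the phosphonium leaving group and the tertiary oxygen closes with retention at the stereocenter, returning to the route at 20 without a new compound (F0).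

**Step 14.** The tertiary benzylic oxirane may open or rearrange during the oxidative ether cleavage, either through the acidity of the reduced quinone or through capture of the oxocarbenium ion by the oxirane oxygen. The fallback removes the ether before the oxirane exists. From 18 the tosylate 19 would be isolated and then treated with DDQ under the same buffered conditions to give 2-{(2R)-1,2-dihydroxy-3-[(4-methylbenzenesulfonyl)oxy]propan-2-yl}-5-[(2-methylpropanoyloxy)methyl]phenyl 2-methylpropanoate F4. F4 would be closed with DBU at 0 °C, returning to the route at 21. Here 3-exo closure by the tertiary oxygen must outrun 4-exo closure by the primary one, and the reaction must be stopped before the alkoxide of 21 can rearrange.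

## Further compounds

F0 | step 10 | none | none
F1 | step 7 | ethyl 2-{2-[tert-butyl(dimethyl)silyloxy]-4-[(2-methylpropanoyloxy)methyl]phenyl}-3-hydroxypropanoate (racemic) | CCOC(=O)C(CO)c1ccc(COC(=O)C(C)C)cc1O[Si](C)(C)C(C)(C)C
F2 | step 9 | 2-[2-hydroxy-4-(hydroxymethyl)phenyl]-3-[(4-methoxybenzyl)oxy]propanoic acid (racemic) | COc1ccc(COCC(C(=O)O)c2ccc(CO)cc2O)cc1
F3 | step 9 | 6-(hydroxymethyl)-3-{[(4-methoxybenzyl)oxy]methyl}-1-benzofuran-2(3H)-one (racemic) | COc1ccc(COCC2C(=O)Oc3cc(CO)ccc32)cc1
F0 | step 13 | none | none
F4 | step 14 | 2-{(2R)-1,2-dihydroxy-3-[(4-methylbenzenesulfonyl)oxy]propan-2-yl}-5-[(2-methylpropanoyloxy)methyl]phenyl 2-methylpropanoate | Cc1ccc(S(=O)(=O)OC[C@](O)(CO)c2ccc(COC(=O)C(C)C)cc2OC(=O)C(C)C)cc1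
A1 | alternative 1 | 1-{2-[tert-butyl(dimethyl)silyloxy]-4-({[tert-butyl(dimethyl)silyl]oxy}methyl)phenyl}-2-[(4-methoxybenzyl)oxy]ethan-1-one | COc1ccc(COCC(=O)c2ccc(CO[Si](C)(C)C(C)(C)C)cc2O[Si](C)(C)C(C)(C)C)cc1
A2 | alternative 1 | tert-butyl{[3-[tert-butyl(dimethyl)silyloxy]-4-{(2S)-2-[(4-methoxybenzyloxy)methyl]oxiran-2-yl}phenyl]methoxy}dimethylsilane | COc1ccc(COC[C@]2(c3ccc(CO[Si](C)(C)C(C)(C)C)cc3O[Si](C)(C)C(C)(C)C)CO2)cc1
A3 | alternative 2 | 2-{2-[tert-butyl(dimethyl)silyloxy]-4-({[tert-butyl(dimethyl)silyl]oxy}methyl)phenyl}-4,4,5,5-tetramethyl-1,3,2-dioxaborolane | CC(C)(C)[Si](C)(C)OCc1ccc(B2OC(C)(C)C(C)(C)O2)c(O[Si](C)(C)C(C)(C)C)c1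
A4 | alternative 2 | ethyl 3-[(4-methoxybenzyl)oxy]-2-oxopropanoate | CCOC(=O)C(=O)COCc1ccc(OC)cc1
A5 | alternative 2 | ethyl (2S)-2-{2-[tert-butyl(dimethyl)silyloxy]-4-({[tert-butyl(dimethyl)silyl]oxy}methyl)phenyl}-2-hydroxy-3-[(4-methoxybenzyl)oxy]propanoate | CCOC(=O)[C@](O)(c1ccc(CO[Si](C)(C)C(C)(C)C)cc1O[Si](C)(C)C(C)(C)C)COCc1ccc(OC)cc1
A6 | alternative 3 | 2-(3-hydroxyoxetan-3-yl)-5-[(2-methylpropanoyloxy)methyl]phenyl 2-methylpropanoate | CC(C)C(=O)OCc1ccc(C2(O)COC2)c(OC(=O)C(C)C)c1
A7 | alternative 3 | 2-[(2R)-1-bromo-2,3-dihydroxypropan-2-yl]-5-[(2-methylpropanoyloxy)methyl]phenyl 2-methylpropanoate | OC[C@](O)(c1ccc(COC(=O)C(C)C)cc1OC(=O)C(C)C)CBr
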